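## Retrosynthetic overview

1. The target comes from its ring C 7‑O‑methyl ether by a final O‑demethylation.
2. The ring A C6–ring B C8 biaryl bond is cut to a ring A 6‑bromide (borylated in the flask) and 8‑iodoumbelliferone (Suzuki–Miyaura).
3. Key disconnection: the enol aryl ether C–O bond between O7 of ring A and C3 of ring C, cut to 6‑bromo‑7‑hydroxycoumarin and 7‑methoxycoumarin‑3‑carboxylic acid (new copper‑mediated photodecarboxylative aryloxylation).
4. Ring order: ring A is built first by Pechmann annulation of 4‑bromoresorcinol; rings B and C are bought as intact coumarins; no ring is formed after the ether bond.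

Assumption: the target has no stereocentre and its ring A–ring B axis (three small oxygen ortho substituents) is taken as freely rotating at room temperature, so the SMILES describes one achiral compound and no stereocontrol is needed.

## Route

Step 1
Reactants: 1 4‑bromoresorcinol (4‑bromobenzene‑1,3‑diol)
Product: 2 6‑bromo‑7‑hydroxy‑2H‑chromen‑2‑one (6‑bromo‑7‑hydroxycoumarin)
Conditions: DL‑malic acid (1.1 equiv), conc. H2SO4, 110 °C, 2 h; ice
Reagents that add atoms: DL‑malic acid, OC(CC(=O)O)C(=O)O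
Why: von Pechmann condensation – malic acid loses CO and water in hot H2SO4 to give formylacetic acid, which attacks the unhindered activated carbon of 1 (para to one OH, ortho to the other) and lactonises onto the neighbouring OH, placing Br at C6 and the free OH at C7.

Step 2
Reactants: 3 umbelliferone (7‑hydroxy‑2H‑chromen‑2‑one)
Product: 4 7‑hydroxy‑8‑iodo‑2H‑chromen‑2‑one
Conditions: I2 (1.05 equiv), KI, 25% aq NH3, 20 °C; then 2 M HCl to pH 2
Reagents that add atoms: iodine, II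
Why: electrophilic aromatic iodination of the phenoxide, which goes to C8 (flanked by O7 and the ring oxygen), the most nucleophilic carbon of umbelliferone.

Step 3
Reactants: 2 6‑bromo‑7‑hydroxy‑2H‑chromen‑2‑one (1.0 equiv); 5 7‑methoxy‑2‑oxo‑2H‑chromene‑3‑carboxylic acid (1.5 equiv)
Product: 6 3‑[(6‑bromo‑2‑oxo‑2H‑chromen‑7‑yl)oxy]‑7‑methoxy‑2H‑chromen‑2‑one
Conditions: Cu(OTf)2 (2.5 equiv), Li2CO3 (2 equiv), MeCN (0.05 M), 395 nm LEDs, 35 °C, N2
Reagents that add atoms: none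
Why: Proposed new method: copper‑mediated photodecarboxylative C3‑aryloxylation of a coumarin‑3‑carboxylic acid – the divalent copper carboxylate of 5 undergoes ligand‑to‑metal charge transfer at 395 nm to an acyloxyl radical that loses CO2, the coumarin‑3‑yl sigma radical is trapped by the divalent copper aryloxide of 2 to give a trivalent alkenyl(aryloxy)copper species, and C–O reductive elimination forms the O7–C3 bond exactly at the former carboxyl carbon, with the second equivalent of Cu(OTf)2 as the oxidant; the C–Br bond and the lactones should survive because nothing present inserts into C–Br at 35 °C; the closest known reaction types are the copper LMCT decarboxylative hydroxylation, halogenation and borylation of aryl carboxylic acids and the Chan–Lam C–O reductive elimination, neither shown for an alkenyl acid or with a phenol as oxygen partner.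

Step 4
Reactants: 6 3‑[(6‑bromo‑2‑oxo‑2H‑chromen‑7‑yl)oxy]‑7‑methoxy‑2H‑chromen‑2‑one; 4 7‑hydroxy‑8‑iodo‑2H‑chromen‑2‑one (1.2 equiv)
Product: 8 3‑{[6‑(7‑hydroxy‑2‑oxo‑2H‑chromen‑8‑yl)‑2‑oxo‑2H‑chromen‑7‑yl]oxy}‑7‑methoxy‑2H‑chromen‑2‑one, via pinacol boronate 7 (not isolated)
Conditions: Pd(OAc)2 (5 mol%), XPhos (2‑dicyclohexylphosphino‑2',4',6'‑triisopropylbiphenyl, 10 mol%), B2pin2 (1.2 equiv), KOAc (3 equiv), 1,4‑dioxane, 100 °C; then 4, 3 M aq K3PO4 (4 equiv), 90 °C; 1 M HCl work‑up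
Reagents that add atoms: bis(pinacolato)diboron, CC1(C)OB(OC1(C)C)B1OC(C)(C)C(C)(C)O1 (supplies the boryl group of 7 only; none of its atoms remain in 8)
Why: Miyaura borylation then Suzuki–Miyaura coupling in one pot – with the weak base KOAc zerovalent palladium borylates the C–Br bond of 6 without homocoupling, and after K3PO4 is added the same catalyst couples boronate 7 with the C–I bond of 4; boron sits on the singly ortho‑oxygenated ring A carbon (slow protodeboronation), the halide on the doubly ortho‑oxygenated C8 of ring B, and the acid work‑up recloses any opened lactone.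

Step 5
Reactants: 8 3‑{[6‑(7‑hydroxy‑2‑oxo‑2H‑chromen‑8‑yl)‑2‑oxo‑2H‑chromen‑7‑yl]oxy}‑7‑methoxy‑2H‑chromen‑2‑one
Product: 9 7‑hydroxy‑3‑{[6‑(7‑hydroxy‑2‑oxo‑2H‑chromen‑8‑yl)‑2‑oxo‑2H‑chromen‑7‑yl]oxy}‑2H‑chromen‑2‑one (target)
Conditions: BBr3 (8 equiv), CH2Cl2, −78 °C to 20 °C, 12 h; H2O quench
Reagents that add atoms: none
Why: Lewis‑acid O‑demethylation of an aryl methyl ether – bromide attacks only the sp3 methyl carbon of the boron‑complexed ether, so the enol aryl ether (both carbons sp2), the three lactones and the biaryl are untouched.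

## Compound list

1 | 4‑bromoresorcinol (4‑bromobenzene‑1,3‑diol) | Oc1ccc(Br)c(O)c1 | starting material
2 | 6‑bromo‑7‑hydroxy‑2H‑chromen‑2‑one | O=c1ccc2cc(Br)c(O)cc2o1 | intermediate
3 | umbelliferone (7‑hydroxy‑2H‑chromen‑2‑one) | O=c1ccc2ccc(O)cc2o1 | starting material
4 | 7‑hydroxy‑8‑iodo‑2H‑chromen‑2‑one | O=c1ccc2ccc(O)c(I)c2o1 | intermediate
5 | 7‑methoxy‑2‑oxo‑2H‑chromene‑3‑carboxylic acid | COc1ccc2cc(C(=O)O)c(=O)oc2c1 | starting material
6 | 3‑[(6‑bromo‑2‑oxo‑2H‑chromen‑7‑yl)oxy]‑7‑methoxy‑2H‑chromen‑2‑one | COc1ccc2cc(Oc3cc4oc(=O)ccc4cc3Br)c(=O)oc2c1 | intermediate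
7 | 7‑methoxy‑3‑{[2‑oxo‑6‑(4,4,5,5‑tetramethyl‑1,3,2‑dioxaborolan‑2‑yl)‑2H‑chromen‑7‑yl]oxy}‑2H‑chromen‑2‑one (not isolated) | COc1ccc2cc(Oc3cc4oc(=O)ccc4cc3B5OC(C)(C)C(C)(C)O5)c(=O)oc2c1 | intermediate
8 | 3‑{[6‑(7‑hydroxy‑2‑oxo‑2H‑chromen‑8‑yl)‑2‑oxo‑2H‑chromen‑7‑yl]oxy}‑7‑methoxy‑2H‑chromen‑2‑one | O=c1ccc2cc(-c3c(O)ccc4ccc(=O)oc34)c(Oc3cc4ccc(OC)cc4oc3=O)cc2o1 | intermediate
9 | 7‑hydroxy‑3‑{[6‑(7‑hydroxy‑2‑oxo‑2H‑chromen‑8‑yl)‑2‑oxo‑2H‑chromen‑7‑yl]oxy}‑2H‑chromen‑2‑one | O=c1ccc2cc(-c3c(O)ccc4ccc(=O)oc34)c(Oc3cc4ccc(O)cc4oc3=O)cc2o1 | target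

## Step count and risk

Total steps: 5. Longest linear sequence: 4 (steps 1, 3, 4, 5). Step 2 is a one‑step side branch.

The three steps most likely to fail:

**Step 3 (the proposed new step).** The risks are:
- the phenolate of 2 absorbs near 395 nm and may screen the copper carboxylate;
- divalent copper may oxidise the aryloxide to an aryloxyl radical;
- the coumarin‑3‑yl radical may abstract hydrogen, giving 7‑methoxycoumarin;
- the carboxylate may take the place of the aryloxide in the reductive elimination;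
- the coumarins may photodimerise.

The fallback uses known chemistry; it sets out from 2 and comes back to the route at 6. Williamson alkylation of 2 with tert‑butyl bromoacetate (K2CO3, acetone, reflux) gives tert‑butyl 2‑[(6‑bromo‑2‑oxo‑2H‑chromen‑7‑yl)oxy]acetate F1, which still makes the key C–O bond, now by SN2. TFA in CH2Cl2 frees 2‑[(6‑bromo‑2‑oxo‑2H‑chromen‑7‑yl)oxy]acetic acid F2. A Perkin–Oglialoro condensation of this acid with purchased 2‑hydroxy‑4‑methoxybenzaldehyde (COc1ccc(C=O)c(O)c1) in Ac2O/Et3N at 110 °C then builds ring C around the ether carbon and gives 6.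

**Step 4 (one‑pot borylation/Suzuki).** The risks are a hindered coupling next to a free phenoxide, protodeboronation of 7 and base‑opened lactones. The fallback changes the coupling type and the polarity; it sets out from 4 and comes back at 8. Compound 4 is protected with MOMCl/iPr2NEt in CH2Cl2 to give 8‑iodo‑7‑(methoxymethoxy)‑2H‑chromen‑2‑one F3. Zinc dust and LiCl in THF at 40 °C insert into the C–I bond to give [7‑(methoxymethoxy)‑2‑oxo‑2H‑chromen‑8‑yl]zinc iodide F4, which cannot protodemetalate under anhydrous conditions. Negishi coupling of this reagent with isolated 6 (Pd(OAc)2, SPhos (2‑dicyclohexylphosphino‑2',6'‑dimethoxybiphenyl), THF, 60 °C) gives 7‑methoxy‑3‑({6‑[7‑(methoxymethoxy)‑2‑oxo‑2H‑chromen‑8‑yl]‑2‑oxo‑2H‑chromen‑7‑yl}oxy)‑2H‑chromen‑2‑one F5. HCl in MeOH removes the MOM group and gives 8.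

**Step 5 (late BBr3 demethylation).** The risks are poor solubility of the tris‑lactone, incomplete cleavage and loss of material on a precious intermediate. The fallback removes the need for a demethylation by changing the ring C protecting group; it sets out from 2 and comes back at 9. Acid F2 (made from 2 through F1 as above) is condensed with purchased 2,4‑dihydroxybenzaldehyde (Oc1ccc(C=O)c(O)c1) in Ac2O/Et3N to give 3‑[(6‑bromo‑2‑oxo‑2H‑chromen‑7‑yl)oxy]‑2‑oxo‑2H‑chromen‑7‑yl acetate F6. Under the step 4 conditions this is borylated to 2‑oxo‑3‑{[2‑oxo‑6‑(4,4,5,5‑tetramethyl‑1,3,2‑dioxaborolan‑2‑yl)‑2H‑chromen‑7‑yl]oxy}‑2H‑chromen‑7‑yl acetate F7 and coupled with 4 to give 3‑{[6‑(7‑hydroxy‑2‑oxo‑2H‑chromen‑8‑yl)‑2‑oxo‑2H‑chromen‑7‑yl]oxy}‑2‑oxo‑2H‑chromen‑7‑yl acetate F8. The aqueous K3PO4 hydrolyses this acetate in the same pot, so acid work‑up gives 9 directly.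

## Further compounds

F1 | step 3 | tert‑butyl 2‑[(6‑bromo‑2‑oxo‑2H‑chromen‑7‑yl)oxy]acetate | CC(C)(C)OC(=O)COc1cc2oc(=O)ccc2cc1Br
F2 | step 3 | 2‑[(6‑bromo‑2‑oxo‑2H‑chromen‑7‑yl)oxy]acetic acid | OC(=O)COc1cc2oc(=O)ccc2cc1Br
F3 | step 4 | 8‑iodo‑7‑(methoxymethoxy)‑2H‑chromen‑2‑one | COCOc1ccc2ccc(=O)oc2c1I
F4 | step 4 | [7‑(methoxymethoxy)‑2‑oxo‑2H‑chromen‑8‑yl]zinc iodide | COCOc1ccc2ccc(=O)oc2c1[Zn]I
F5 | step 4 | 7‑methoxy‑3‑({6‑[7‑(methoxymethoxy)‑2‑oxo‑2H‑chromen‑8‑yl]‑2‑oxo‑2H‑chromen‑7‑yl}oxy)‑2H‑chromen‑2‑one | COCOc1ccc2ccc(=O)oc2c1-c1cc2ccc(=O)oc2cc1Oc1cc2ccc(OC)cc2oc1=O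
F6 | step 5 | 3‑[(6‑bromo‑2‑oxo‑2H‑chromen‑7‑yl)oxy]‑2‑oxo‑2H‑chromen‑7‑yl acetate | CC(=O)Oc1ccc2cc(Oc3cc4oc(=O)ccc4cc3Br)c(=O)oc2c1
F7 | step 5 | 2‑oxo‑3‑{[2‑oxo‑6‑(4,4,5,5‑tetramethyl‑1,3,2‑dioxaborolan‑2‑yl)‑2H‑chromen‑7‑yl]oxy}‑2H‑chromen‑7‑yl acetate | CC(=O)Oc1ccc2cc(Oc3cc4oc(=O)ccc4cc3B5OC(C)(C)C(C)(C)O5)c(=O)oc2c1
F8 | step 5 | 3‑{[6‑(7‑hydroxy‑2‑oxo‑2H‑chromen‑8‑yl)‑2‑oxo‑2H‑chromen‑7‑yl]oxy}‑2‑oxo‑2H‑chromen‑7‑yl acetate | CC(=O)Oc1ccc2cc(Oc3cc4oc(=O)ccc4cc3-c3c(O)ccc4ccc(=O)oc34)c(=O)oc2c1
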